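All runs were computed with constants of no real substance, noise included.

Time in this flask, alder, is best counted in powers of ten.

| flask | substrate | remark | time |
|---|---|---|---|
| alder | 0.010 M | the very flask that is asked about, followed so far |  |
| cedar | 0.015 M | run made earlier |  |
| flask | 0.010 M |  | 4.0 min |

alder run (percent of the substrate charged)

| time / s | substrate / % | target / % |
|---|---|---|
| 10.0 | 27.7 | 40.6 |
| 25.0 | 22.4 | 31.3 |
| 50.0 | 17.6 | 25.5 |
| 80.0 | 14.5 | 21.2 |

cedar run (percent of the substrate charged)

| time / min | substrate / % | target / % |
|---|---|---|
| 0.333 | 24.2 | 34.7 |
| 0.667 | 18.9 | 27.5 |
| 1.50 | 14.3 | 20.1 |
| 4.00 | 10.6 | 16.8 |

(each reading ± 0.5 percentage points)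

* why nothing more happens at 4.0 min, or that something still does (it is still moving / forward and back rates have come level / all of the substrate has reacted)
* part of the substrate gone at 4.0 min
* the target standing at 4.0 min, as a percentage of the substrate charged
* the isomer of the product A standing at 4.0 min, as a percentage of the substrate charged

- the earlier runs were read with a standard deviation of 0.5 percentage points
- steps under discussion: substrate <-> isomer of the product A; substrate <-> target; substrate <-> isomer of the product B
- the reaction counts as stopped when no species that holds the substrate changes by six tenths of a point or more over the second half of the time

In the first instants, target forms from substrate: by the first alder reading, at 10.0 s, target already stands at 1.47 times substrate. The two therefore behave as one pool, a pre-equilibrium.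

In the middle of the run, this pool falls, and what it loses stands in the two isomers taken together, which are not read. The cedar readings fall on the same time axis as the alder readings, so the last cedar pool, 27.4% at 4.00 min, can serve as the end of the alder pool. Above that end, the alder pool stands 26 percentage points at 25.0 s and 8.3 points at 80.0 s. On logarithms these readings give 1.83 min: the decade time, in which the distance from the end falls tenfold.

Towards the end, the asked time spans 2.19 decade times. At half of it the alder pool still has 3.6 points to lose, and at the ratio of the first reading substrate takes 1.5 points of that, against the stopping limit. My reckoning is therefore that alder is still moving, with 89.4% of the substrate gone and target near 16.8%. The unread 72.6% holds both isomers, and the readings give their sum without dividing it.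

The forecast says it is still moving, with 89.2% gone, target 16.2% and isomer of the product A 36%, noting that the “labels can't say which is the fast, minor isomer”.

The flask gives it is still moving, 88.2% gone, target 16.6% and isomer of the product A 62.7%.

    substrate ⇌ isomer of the product A (K = 5.40, k = 0.0420 s⁻¹)
    substrate ⇌ target (K = 1.40, k = 0.460 s⁻¹)
    substrate ⇌ isomer of the product B (K = 0.750, k = 0.0570 s⁻¹)

The largest change over the second half is 4.8 points. At half time, isomer of the product A stands 5.2 points below its value at 40.0 min. The decade time shrinks that distance to 0.42 points by the asked time, and the flask shows 0.49 points.

Read backwards, the same distance puts the neighbour flask, stopped at 1.5 min, at 53.3% of isomer of the product A. That neighbour flask gives 53.7%.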